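## Retrosynthetic overview

1. The last C–C bond is lactone Cα–CH2(aryl). It is made by anti-alkylation of a β-substituted γ-butyrolactone enolate (fragment B) with a dihydrobenzofuran-5-ylmethyl bromide (fragment A). Five silyl ethers are then removed together.
2. Fragment B: the lactone ring and its Cβ/carbinol stereo pair come from one L-proline anti cross-aldol of methyl 4-oxobutanoate with O-TIPS-vanillin, followed by reduction and lactonisation.
3. Fragment A: the dihydrofuran ring (O1–C2–C3–C3a–C7a) is not closed as such. It is cut out of the six-membered pyranone ring (O1–C2–C3–C4–C4a–C8a) of a (2S)-flavanone by an iodine(III) 1,2-aryl shift. The shift moves C4a from C4 to C3 and pushes C4 out of the ring as the ester carbon, which later becomes the CH2OH carbon.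
4. Enabling feature: C3 of the dihydrofuran ring carries both arene carbon C3a and a one-carbon oxygenated branch, next to the O1–C2(aryl) stereocentre. O1 on C7a, ortho to the migrating carbon, stabilises the bridged phenonium ion. C2, set once by Pd-catalysed conjugate arylation of a chromone, dictates C3.
5. Ring order: pyranone (step 2), then dihydrofuran by contraction (step 5). The lactone (step 12) is made separately, followed by union (step 14) and deprotection (step 15).

Key step: step 5

Assumption: the facial sense of the pyridine-oxazoline/palladium catalyst on the chromone is taken to be the one known for cyclic enones. This calls for the (R)-ligand to reach the (2S)-flavanone. If the sense were opposite, the (S)-ligand would be used and nothing else changes.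

## Route

Step 1
Reactants: 1 1-(2-hydroxy-3-methoxyphenyl)ethan-1-one
Product: 2 1-(5-bromo-2-hydroxy-3-methoxyphenyl)ethan-1-one
Conditions: NBS, MeCN, 0 °C → rt
Reagents that add atoms: N-bromosuccinimide O=C1CCC(=O)N1Br
Why: Electrophilic aromatic bromination, in which the free phenol directs to its only open para position (C5) because both ortho positions are blocked by acetyl and methoxy.

Step 2
Reactants: 2 1-(5-bromo-2-hydroxy-3-methoxyphenyl)ethan-1-one
Product: 4 6-bromo-8-methoxy-4H-chromen-4-one, via enaminone 3 (not isolated)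
Conditions: Me2NCH(OMe)2, toluene, 100 °C; then conc. HCl, CH2Cl2, 40 °C
Reagents that add atoms: N,N-dimethylformamide dimethyl acetal COC(OC)N(C)C
Why: Standard chromone synthesis, in which condensation gives the enaminone and acid then induces 6-endo addition of the phenol and loss of dimethylamine to build the pyranone ring.

Step 3
Reactants: 5 (4-hydroxy-3-methoxyphenyl)boronic acid
Product: 6 [3-methoxy-4-(pivaloyloxy)phenyl]boronic acid
Conditions: PivCl, Et3N, CH2Cl2, 0 °C → rt; aq. work-up
Reagents that add atoms: pivaloyl chloride CC(C)(C)C(=O)Cl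
Why: Schotten–Baumann-type O-acylation of the phenol, with any mixed boron anhydride hydrolysed on work-up, installs an electron-withdrawing, acid-stable group that tempers this ring for step 5.

Step 4
Reactants: 4 6-bromo-8-methoxy-4H-chromen-4-one; 6 [3-methoxy-4-(pivaloyloxy)phenyl]boronic acid
Product: 7 4-[(2S)-6-bromo-8-methoxy-4-oxochroman-2-yl]-2-methoxyphenyl pivalate
Conditions: Pd(OCOCF3)2 (5 mol %), (R)-4-tert-butyl-2-(pyridin-2-yl)-4,5-dihydrooxazole (6 mol %), NH4PF6 (30 mol %), H2O (5 equiv), ClCH2CH2Cl, 60 °C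
Reagents that add atoms: none
Why: Palladium(II)-catalysed asymmetric conjugate addition of an arylboronic acid to a chromone, in which the ligand-bound aryl–Pd species inserts into C2=C3 on the face left open by the tert-butyl group and sets C2 as S, while the base-free medium avoids retro-oxa-Michael racemisation and the Pd(II)-only cycle leaves the C–Br bond alone.

Step 5
Reactants: 7 4-[(2S)-6-bromo-8-methoxy-4-oxochroman-2-yl]-2-methoxyphenyl pivalate
Product: 10 methyl (2S,3S)-5-bromo-7-methoxy-2-[3-methoxy-4-(pivaloyloxy)phenyl]-2,3-dihydro-1-benzofuran-3-carboxylate, via enol ether 8 (not isolated), via iodane ketal 9 (not isolated)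
Conditions: PhI(OAc)2, H2SO4 (cat.), HC(OMe)3, rt; aq. NaHCO3 work-up
Reagents that add atoms: trimethyl orthoformate COC(OC)OC; (diacetoxyiodo)benzene CC(=O)OI(OC(C)=O)c1ccccc1 (its atoms stay only in intermediate 9)
Why: Acid and orthoformate turn the C4 ketone into enol ether 8, the iodine(III) electrophile adds to C3 on the face away from the C2 aryl group while methanol caps C4, and in the resulting diequatorial iodane ketal 9 the ring bond C4–C4a, antiperiplanar to the equatorial C3–I bond, migrates to C3 as iodobenzene leaves, the dimethoxycarbenium ion at the expelled C4 collapsing to the methyl ester. The closest known reaction type is exactly this oxidative 1,2-aryl shift of flavanones with iodine(III) or thallium(III) in orthoformate, the cyclic version of the aryl alkyl ketone to 2-arylalkanoate rearrangement. The five-membered ring closes by ipso attack of C4a on C3 (3-exo-tet closure to a spiro phenonium ion) followed by cleavage of C4–C4a, so the six-membered O1–C2–C3–C4–C4a–C8a ring becomes the O1–C2–C3–C3a–C7a ring without any open-chain stage. C3 is controlled by C2 through two stereospecific events, anti addition of iodine and inversion in the shift, which place the ester trans to the aryl group, and C2 itself is not touched because the acidic, base-free medium does not open the pyranone by retro-oxa-Michael reaction. The step needs the A-ring shift to win over the shift of the C2 aryl group (isoflavone), over elimination (flavone) and over methanolysis at C3: O1 ortho to C4a raises the migratory aptitude of the A ring, the pivalate lowers that of the other ring and shields it from the oxidant, and in the diequatorial conformer the C2–aryl bond is gauche, not anti, to C3–I.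

Step 6
Reactants: 10 methyl (2S,3S)-5-bromo-7-methoxy-2-[3-methoxy-4-(pivaloyloxy)phenyl]-2,3-dihydro-1-benzofuran-3-carboxylate
Product: 11 4-[(2S,3R)-5-bromo-3-(hydroxymethyl)-7-methoxy-2,3-dihydro-1-benzofuran-2-yl]-2-methoxyphenol
Conditions: LiAlH4, THF, 0 °C; aq. NaOH work-up
Reagents that add atoms: none
Why: Hydride reduction takes the ester to the primary alcohol and removes the pivalate in the same operation, while at 0 °C the aryl bromide and both stereocentres should stay untouched (the descriptor at C3 changes only through the priority rules).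

Step 7
Reactants: 11 4-[(2S,3R)-5-bromo-3-(hydroxymethyl)-7-methoxy-2,3-dihydro-1-benzofuran-2-yl]-2-methoxyphenol
Product: 12 (2S,3R)-5-bromo-2-[4-(tert-butyldimethylsilyloxy)-3-methoxyphenyl]-3-[(tert-butyldimethylsilyloxy)methyl]-7-methoxy-2,3-dihydro-1-benzofuran
Conditions: TBSCl, imidazole, DMF, rt
Reagents that add atoms: tert-butyldimethylsilyl chloride CC(C)(C)[Si](C)(C)Cl
Why: Imidazole-promoted silylation covers the phenol and the primary alcohol in one operation with groups that survive organolithium and enolate chemistry and fall to fluoride.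

Step 8
Reactants: 12 (2S,3R)-5-bromo-2-[4-(tert-butyldimethylsilyloxy)-3-methoxyphenyl]-3-[(tert-butyldimethylsilyloxy)methyl]-7-methoxy-2,3-dihydro-1-benzofuran
Product: 14 (2S,3R)-2-[4-(tert-butyldimethylsilyloxy)-3-methoxyphenyl]-3-[(tert-butyldimethylsilyloxy)methyl]-7-methoxy-2,3-dihydro-1-benzofuran-5-carbaldehyde, via aryllithium 13 (not isolated)
Conditions: n-BuLi, THF, −78 °C; DMF, −78 → 0 °C; H2O
Reagents that add atoms: N,N-dimethylformamide CN(C)C=O; n-butyllithium [Li]CCCC (lithium stays only in intermediate 13)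
Why: Bromine–lithium exchange is faster at −78 °C than any deprotonation of the dihydrofuran ring, and the Bouveault aldehyde synthesis with DMF delivers the C5 formyl group.

Step 9
Reactants: 14 (2S,3R)-2-[4-(tert-butyldimethylsilyloxy)-3-methoxyphenyl]-3-[(tert-butyldimethylsilyloxy)methyl]-7-methoxy-2,3-dihydro-1-benzofuran-5-carbaldehyde
Product: 15 {(2S,3R)-2-[4-(tert-butyldimethylsilyloxy)-3-methoxyphenyl]-3-[(tert-butyldimethylsilyloxy)methyl]-7-methoxy-2,3-dihydro-1-benzofuran-5-yl}methanol
Conditions: NaBH4, EtOH/THF, 0 °C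
Reagents that add atoms: none
Why: Borohydride reduction of an aromatic aldehyde is fast at 0 °C, so the phenolic silyl ether should not see prolonged basic alcohol.

Step 10
Reactants: 15 {(2S,3R)-2-[4-(tert-butyldimethylsilyloxy)-3-methoxyphenyl]-3-[(tert-butyldimethylsilyloxy)methyl]-7-methoxy-2,3-dihydro-1-benzofuran-5-yl}methanol
Product: 16 (2S,3R)-5-(bromomethyl)-2-[4-(tert-butyldimethylsilyloxy)-3-methoxyphenyl]-3-[(tert-butyldimethylsilyloxy)methyl]-7-methoxy-2,3-dihydro-1-benzofuran
Conditions: CBr4, PPh3, CH2Cl2, 0 °C; used at once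
Reagents that add atoms: carbon tetrabromide BrC(Br)(Br)Br
Why: The Appel reaction converts the benzylic alcohol into the bromide under neutral conditions that spare the silyl ethers and the benzylic C2–O1 bond.

Step 11
Reactants: 17 vanillin (4-hydroxy-3-methoxybenzaldehyde)
Product: 18 3-methoxy-4-(triisopropylsilyloxy)benzaldehyde
Conditions: TIPSCl, imidazole, DMF, rt
Reagents that add atoms: triisopropylsilyl chloride CC(C)[Si](Cl)(C(C)C)C(C)C
Why: Imidazole-promoted silylation, with the bulky TIPS group chosen because a silyl ether para to a formyl group is otherwise easily lost to carboxylate or water in DMF.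

Step 12
Reactants: 18 3-methoxy-4-(triisopropylsilyloxy)benzaldehyde; 19 methyl 4-oxobutanoate
Product: 22 (4R)-4-{(R)-hydroxy[3-methoxy-4-(triisopropylsilyloxy)phenyl]methyl}dihydrofuran-2(3H)-one, via aldol aldehyde 20 (not isolated), via diol ester 21 (not isolated)
Conditions: L-proline (30 mol %), DMF, 4 °C, slow addition of 19; then MeOH, NaBH4, 0 °C; aq. NH4Cl work-up
Reagents that add atoms: none
Why: Proline enamine catalysis of a cross-aldol reaction, in which the E-enamine of 19 attacks the Re face of the non-enolisable aldehyde through the acid-organised chair transition state and sets Cβ and the carbinol carbon in one anti-selective event, after which borohydride reduces the formyl group and the primary alkoxide lactonises onto the methyl ester.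

Step 13
Reactants: 22 (4R)-4-{(R)-hydroxy[3-methoxy-4-(triisopropylsilyloxy)phenyl]methyl}dihydrofuran-2(3H)-one
Product: 23 (4R)-4-{(R)-[3-methoxy-4-(triisopropylsilyloxy)phenyl](triethylsilyloxy)methyl}dihydrofuran-2(3H)-one
Conditions: TESCl, imidazole, DMAP (cat.), CH2Cl2, 0 °C → rt
Reagents that add atoms: triethylsilyl chloride CC[Si](Cl)(CC)CC
Why: Silylation blocks the γ-hydroxyl group so that no alkoxide can translactonise in the enolate step, and the TES group is labile enough for the mild final cleavage.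

Step 14
Reactants: 23 (4R)-4-{(R)-[3-methoxy-4-(triisopropylsilyloxy)phenyl](triethylsilyloxy)methyl}dihydrofuran-2(3H)-one; 16 (2S,3R)-5-(bromomethyl)-2-[4-(tert-butyldimethylsilyloxy)-3-methoxyphenyl]-3-[(tert-butyldimethylsilyloxy)methyl]-7-methoxy-2,3-dihydro-1-benzofuran
Product: 25 penta-O-silylated target, (3R,4R)-3-({(2S,3R)-2-[4-(tert-butyldimethylsilyloxy)-3-methoxyphenyl]-3-[(tert-butyldimethylsilyloxy)methyl]-7-methoxy-2,3-dihydro-1-benzofuran-5-yl}methyl)-4-{(R)-[3-methoxy-4-(triisopropylsilyloxy)phenyl](triethylsilyloxy)methyl}dihydrofuran-2(3H)-one, via lithium enolate 24 (not isolated)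
Conditions: LiHMDS, THF, −78 °C; then 16, DMPU, −78 → −30 °C
Reagents that add atoms: lithium hexamethyldisilazide [Li]N([Si](C)(C)C)[Si](C)(C)C (lithium stays only in intermediate 24)
Why: Alkylation of a β-substituted γ-butyrolactone enolate with a benzylic bromide, the standard union in lignan lactone synthesis, takes place on the face opposite the bulky Cβ substituent and sets Cα as R (3,4-trans).

Step 15
Reactants: 25 penta-O-silylated target
Product: 26 target, (3R,4R)-4-[(R)-hydroxy(4-hydroxy-3-methoxyphenyl)methyl]-3-{[(2S,3R)-2-(4-hydroxy-3-methoxyphenyl)-3-(hydroxymethyl)-7-methoxy-2,3-dihydro-1-benzofuran-5-yl]methyl}dihydrofuran-2(3H)-one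
Conditions: TBAF/AcOH (1:1, excess), THF, 0 °C → rt
Reagents that add atoms: none
Why: Buffered fluoride cleaves all five Si–O bonds while acetic acid keeps the freed phenols protonated, so that p-quinone methide formation at the carbinol carbon or at C2 and translactonisation onto the free carbinol oxygen should not set in and no stereocentre is touched.

## Compound list

1 | 1-(2-hydroxy-3-methoxyphenyl)ethan-1-one | CC(=O)c1cccc(OC)c1O | starting material
2 | 1-(5-bromo-2-hydroxy-3-methoxyphenyl)ethan-1-one | CC(=O)c1cc(Br)cc(OC)c1O | intermediate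
3 | (E)-1-(5-bromo-2-hydroxy-3-methoxyphenyl)-3-(dimethylamino)prop-2-en-1-one | CN(C)/C=C/C(=O)c1cc(Br)cc(OC)c1O | intermediate
4 | 6-bromo-8-methoxy-4H-chromen-4-one | COc1cc(Br)cc2c1OC=CC2=O | intermediate
5 | (4-hydroxy-3-methoxyphenyl)boronic acid | COc1cc(B(O)O)ccc1O | starting material
6 | [3-methoxy-4-(pivaloyloxy)phenyl]boronic acid | COc1cc(B(O)O)ccc1OC(=O)C(C)(C)C | intermediate
7 | 4-[(2S)-6-bromo-8-methoxy-4-oxochroman-2-yl]-2-methoxyphenyl pivalate | COc1cc(Br)cc2c1O[C@@H](CC2=O)c1ccc(OC(=O)C(C)(C)C)c(OC)c1 | intermediate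
8 | 4-[(2S)-6-bromo-4,8-dimethoxy-2H-chromen-2-yl]-2-methoxyphenyl pivalate | COc1cc(Br)cc2c1O[C@@H](C=C2OC)c1ccc(OC(=O)C(C)(C)C)c(OC)c1 | intermediate
9 | 4-{(2R,3R)-3-[acetoxy(phenyl)-λ3-iodanyl]-6-bromo-4,4,8-trimethoxychroman-2-yl}-2-methoxyphenyl pivalate (aryl and iodanyl trans, both equatorial) | COc1cc(Br)cc2c1O[C@@H]([C@@H](I(OC(C)=O)c1ccccc1)C2(OC)OC)c1ccc(OC(=O)C(C)(C)C)c(OC)c1 | intermediate
10 | methyl (2S,3S)-5-bromo-7-methoxy-2-[3-methoxy-4-(pivaloyloxy)phenyl]-2,3-dihydro-1-benzofuran-3-carboxylate (2,3-trans) | COc1cc([C@H]2Oc3c(OC)cc(Br)cc3[C@@H]2C(=O)OC)ccc1OC(=O)C(C)(C)C | intermediate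
11 | 4-[(2S,3R)-5-bromo-3-(hydroxymethyl)-7-methoxy-2,3-dihydro-1-benzofuran-2-yl]-2-methoxyphenol | COc1cc([C@H]2Oc3c(OC)cc(Br)cc3[C@@H]2CO)ccc1O | intermediate
12 | (2S,3R)-5-bromo-2-[4-(tert-butyldimethylsilyloxy)-3-methoxyphenyl]-3-[(tert-butyldimethylsilyloxy)methyl]-7-methoxy-2,3-dihydro-1-benzofuran | COc1cc([C@H]2Oc3c(OC)cc(Br)cc3[C@@H]2CO[Si](C)(C)C(C)(C)C)ccc1O[Si](C)(C)C(C)(C)C | intermediate
13 | 5-lithio derivative of 12 | COc1cc([C@H]2Oc3c(OC)cc([Li])cc3[C@@H]2CO[Si](C)(C)C(C)(C)C)ccc1O[Si](C)(C)C(C)(C)C | intermediate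
14 | (2S,3R)-2-[4-(tert-butyldimethylsilyloxy)-3-methoxyphenyl]-3-[(tert-butyldimethylsilyloxy)methyl]-7-methoxy-2,3-dihydro-1-benzofuran-5-carbaldehyde | COc1cc([C@H]2Oc3c(OC)cc(C=O)cc3[C@@H]2CO[Si](C)(C)C(C)(C)C)ccc1O[Si](C)(C)C(C)(C)C | intermediate
15 | {(2S,3R)-2-[4-(tert-butyldimethylsilyloxy)-3-methoxyphenyl]-3-[(tert-butyldimethylsilyloxy)methyl]-7-methoxy-2,3-dihydro-1-benzofuran-5-yl}methanol | COc1cc([C@H]2Oc3c(OC)cc(CO)cc3[C@@H]2CO[Si](C)(C)C(C)(C)C)ccc1O[Si](C)(C)C(C)(C)C | intermediate
16 | (2S,3R)-5-(bromomethyl)-2-[4-(tert-butyldimethylsilyloxy)-3-methoxyphenyl]-3-[(tert-butyldimethylsilyloxy)methyl]-7-methoxy-2,3-dihydro-1-benzofuran | COc1cc([C@H]2Oc3c(OC)cc(CBr)cc3[C@@H]2CO[Si](C)(C)C(C)(C)C)ccc1O[Si](C)(C)C(C)(C)C | intermediate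
17 | vanillin | COc1cc(C=O)ccc1O | starting material
18 | 3-methoxy-4-(triisopropylsilyloxy)benzaldehyde | COc1cc(C=O)ccc1O[Si](C(C)C)(C(C)C)C(C)C | intermediate
19 | methyl 4-oxobutanoate | COC(=O)CCC=O | starting material
20 | methyl (3S,4R)-3-formyl-4-hydroxy-4-[3-methoxy-4-(triisopropylsilyloxy)phenyl]butanoate (anti) | COC(=O)C[C@H](C=O)[C@@H](O)c1ccc(O[Si](C(C)C)(C(C)C)C(C)C)c(OC)c1 | intermediate
21 | methyl (3R,4R)-4-hydroxy-3-(hydroxymethyl)-4-[3-methoxy-4-(triisopropylsilyloxy)phenyl]butanoate | COC(=O)C[C@H](CO)[C@@H](O)c1ccc(O[Si](C(C)C)(C(C)C)C(C)C)c(OC)c1 | intermediate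
22 | (4R)-4-{(R)-hydroxy[3-methoxy-4-(triisopropylsilyloxy)phenyl]methyl}dihydrofuran-2(3H)-one | O=C1C[C@H](CO1)[C@@H](O)c1ccc(O[Si](C(C)C)(C(C)C)C(C)C)c(OC)c1 | intermediate
23 | (4R)-4-{(R)-[3-methoxy-4-(triisopropylsilyloxy)phenyl](triethylsilyloxy)methyl}dihydrofuran-2(3H)-one | O=C1C[C@H](CO1)[C@@H](O[Si](CC)(CC)CC)c1ccc(O[Si](C(C)C)(C(C)C)C(C)C)c(OC)c1 | intermediate
24 | lithium enolate of 23 | [Li]OC1=C[C@H](CO1)[C@@H](O[Si](CC)(CC)CC)c1ccc(O[Si](C(C)C)(C(C)C)C(C)C)c(OC)c1 | intermediate
25 | penta-O-silylated target (3R,4R lactone, R carbinol, 2S,3R dihydrobenzofuran) | COc1cc([C@H]2Oc3c(OC)cc(C[C@H]4C(=O)OC[C@@H]4[C@@H](O[Si](CC)(CC)CC)c4ccc(O[Si](C(C)C)(C(C)C)C(C)C)c(OC)c4)cc3[C@@H]2CO[Si](C)(C)C(C)(C)C)ccc1O[Si](C)(C)C(C)(C)C | intermediate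
26 | CNP0233460.1 | COc1cc([C@H]2Oc3c(OC)cc(C[C@H]4C(=O)OC[C@@H]4[C@@H](O)c4ccc(O)c(OC)c4)cc3[C@@H]2CO)ccc1O | target

## Step count

Total step count: 15.
Longest linear sequence: 11 (steps 1, 2, 4, 5, 6, 7, 8, 9, 10, 14, 15).

## Steps most likely to fail

**Step 5.**
- What may go wrong: the shift of the C2 aryl group, elimination of the iodane to the flavone, methanolysis at C3 or oxidation of the electron-rich rings could compete with the wanted A-ring shift.

**Step 12.**
- What may go wrong: addition of the enamine to an electron-rich aldehyde may be so slow that self-aldolisation of 19 takes over, and the anti selectivity may erode.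
- Fallback: it sets out from 18 and comes back at 23. It replaces catalysis by an oxazolidinone auxiliary.
- (R)-4-Benzyloxazolidin-2-one is acylated with pent-4-enoyl chloride (n-BuLi, THF, −78 °C) to the pentenoyl imide F1.
- The magnesium-halide-catalysed anti-aldol addition to 18 (MgCl2, Et3N, TMSCl, EtOAc, rt) works well with electron-rich aromatic aldehydes. It should give, through the chelated Z-enolate attacked opposite the benzyl group, the O-trimethylsilyl anti-aldol imide F2.
- TFA/MeOH frees the anti-aldol imide F3, and TESOTf/2,6-lutidine gives the O-triethylsilyl imide F4.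
- LiBH4 (Et2O/MeOH, 0 °C) removes the auxiliary to give the pentenol F5.
- Lemieux–Johnson oxidation (OsO4 cat., NaIO4, 2,6-lutidine, dioxane/H2O) gives the lactol F6.
- Ley–Griffith oxidation (TPAP, NMO) gives 23.

**Step 4.**
- What may go wrong: insertion into the electron-rich chromone may be slow, 6 may protodeboronate, and the facial selectivity may be insufficient.
- Fallback: it sets out from 4 and 6 and comes back at 7. It separates C–C bond formation from stereocontrol.
- The same addition with an achiral catalyst (Pd(OCOCF3)2, 2,2'-bipyridine, aq. MeOH, 60 °C) gives the racemic flavanone F7.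
- F7 is then resolved kinetically by asymmetric transfer hydrogenation (RuCl[(R,R)-TsDPEN](p-cymene), HCO2H/Et3N, EtOAc, rt, stopped near half conversion).
- The (2R)-enantiomer is reduced to the cis-flavan-4-ol F8, and unreacted (2S)-7 is separated by chromatography.

Further compounds
F1 | step 12 | pentenoyl imide, (R)-4-benzyl-3-(pent-4-enoyl)oxazolidin-2-one | C=CCCC(=O)N1[C@H](Cc2ccccc2)COC1=O
F2 | step 12 | O-trimethylsilyl anti-aldol imide, (R)-4-benzyl-3-[(2S)-2-{(R)-[3-methoxy-4-(triisopropylsilyloxy)phenyl](trimethylsilyloxy)methyl}pent-4-enoyl]oxazolidin-2-one | C=CC[C@H](C(=O)N1[C@H](Cc2ccccc2)COC1=O)[C@@H](O[Si](C)(C)C)c1ccc(O[Si](C(C)C)(C(C)C)C(C)C)c(OC)c1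
F3 | step 12 | anti-aldol imide, (R)-4-benzyl-3-[(2S)-2-{(R)-hydroxy[3-methoxy-4-(triisopropylsilyloxy)phenyl]methyl}pent-4-enoyl]oxazolidin-2-one | C=CC[C@H](C(=O)N1[C@H](Cc2ccccc2)COC1=O)[C@@H](O)c1ccc(O[Si](C(C)C)(C(C)C)C(C)C)c(OC)c1
F4 | step 12 | O-triethylsilyl imide, (R)-4-benzyl-3-[(2S)-2-{(R)-[3-methoxy-4-(triisopropylsilyloxy)phenyl](triethylsilyloxy)methyl}pent-4-enoyl]oxazolidin-2-one | C=CC[C@H](C(=O)N1[C@H](Cc2ccccc2)COC1=O)[C@@H](O[Si](CC)(CC)CC)c1ccc(O[Si](C(C)C)(C(C)C)C(C)C)c(OC)c1
F5 | step 12 | pentenol, (2R)-2-{(R)-[3-methoxy-4-(triisopropylsilyloxy)phenyl](triethylsilyloxy)methyl}pent-4-en-1-ol | C=CC[C@H](CO)[C@@H](O[Si](CC)(CC)CC)c1ccc(O[Si](C(C)C)(C(C)C)C(C)C)c(OC)c1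
F6 | step 12 | lactol, (4R)-4-{(R)-[3-methoxy-4-(triisopropylsilyloxy)phenyl](triethylsilyloxy)methyl}tetrahydrofuran-2-ol (anomeric mixture) | OC1C[C@H](CO1)[C@@H](O[Si](CC)(CC)CC)c1ccc(O[Si](C(C)C)(C(C)C)C(C)C)c(OC)c1
F7 | step 4 | racemic flavanone, rac-4-(6-bromo-8-methoxy-4-oxochroman-2-yl)-2-methoxyphenyl pivalate | COc1cc(Br)cc2c1OC(CC2=O)c1ccc(OC(=O)C(C)(C)C)c(OC)c1
F8 | step 4 | cis-flavan-4-ol, 4-[(2R,4R)-6-bromo-4-hydroxy-8-methoxychroman-2-yl]-2-methoxyphenyl pivalate | COc1cc(Br)cc2c1O[C@H](C[C@H]2O)c1ccc(OC(=O)C(C)(C)C)c(OC)c1
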